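## Retrosynthetic overview

1. Target ⇒ desilylation, then cleavage of the C(sp2)–CH2 bond between the vinylidene carbon and ring A (nickel/cobalt cross-electrophile coupling) ⇒ ring B enol triflate + ring A epoxy mesylate.
2. Ring A epoxy mesylate ⇒ hydroxyl-directed epoxidation of a trans homoallylic alcohol ⇒ epimerisation/Wittig of the cis Diels–Alder adduct of a silyloxymethyl diene with methyl vinyl ketone.
3. Ring B enol triflate ⇒ invertive bromide displacement on a trans-diaxial diol ⇒ epoxidation/hydrolysis of a dienyl triflate ⇒ Diels–Alder adduct of isoprene with methyl vinyl ketone.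
4. Ring order: cyclohexene ring A (step 4), then its oxirane (step 7); cyclohexene ring B separately (step 9); the two ring systems are joined last (step 14).

Assumption: the (S)-oxazaborolidinium catalyst is taken to expose the enone face that gives the (R)-configured acetyl-bearing carbon in both Diels–Alder steps; if the opposite sense is found, the (R)-catalyst is used in both and nothing else changes.

## Route

**Step 1**
Reactants: 1 2-methylbut-1-en-3-yne; 2 formaldehyde (used as paraformaldehyde)
Product: 4 4-methylpent-4-en-2-yn-1-ol, via lithium acetylide 3 (not isolated)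
Conditions: n-BuLi, THF, −78 °C; then (CH2O)n, −78 °C → rt
Reagents that add atoms: none
Why: Alkynylation of formaldehyde, in which n-BuLi removes the acetylenic proton and acetylide 3 adds to depolymerised paraformaldehyde, a standard propargylic alcohol synthesis that creates no stereocentre.

**Step 2**
Reactants: 4 4-methylpent-4-en-2-yn-1-ol
Product: 5 (2E)-4-methylpenta-2,4-dien-1-ol
Conditions: LiAlH4, THF, 0 → 45 °C
Reagents that add atoms: none
Why: Hydroxyl-directed trans-hydroalumination of the propargylic alcohol followed by protonolysis gives only the (E)-allylic alcohol, which fixes the diene geometry needed for a cis (endo) Diels–Alder adduct.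

**Step 3**
Reactants: 5 (2E)-4-methylpenta-2,4-dien-1-ol
Product: 6 tert-butyl(dimethyl){[(2E)-4-methylpenta-2,4-dien-1-yl]oxy}silane
Conditions: TBSCl, imidazole, DMF, 0 °C → rt
Reagents that add atoms: tert-butyldimethylsilyl chloride, CC(C)(C)[Si](C)(C)Cl
Why: Standard silylation (protection) of the primary alcohol so that a free hydroxyl does not quench the boron Lewis acid of step 4.

**Step 4**
Reactants: 6 tert-butyl(dimethyl){[(2E)-4-methylpenta-2,4-dien-1-yl]oxy}silane; 7 but-3-en-2-one (methyl vinyl ketone)
Product: 8 1-[(1R,2S)-2-({[tert-butyl(dimethyl)silyl]oxy}methyl)-4-methylcyclohex-3-en-1-yl]ethan-1-one (cis adduct)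
Conditions: 7 (3 equiv), (S)-1-(2-methylphenyl)-3,3-diphenyltetrahydro-1H,3H-pyrrolo[1,2-c][1,3,2]oxazaborole protonated by HN(SO2CF3)2 (15 mol%), CH2Cl2, −78 → −40 °C
Reagents that add atoms: none
Why: Enantioselective Diels–Alder reaction under chiral oxazaborolidinium (cationic boron Lewis acid) catalysis, in which the 1-CH2OTBS and 3-methyl groups of 6 steer the acetyl group to the same carbon so that one regioisomer forms, the endo transition state gives the cis adduct, and the shielded enone face fixes the CH2O-bearing carbon as (S), which is kept to the target, while the minor exo isomer is removed on silica because after epimerisation it would feed the opposite enantiomeric series.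

**Step 5**
Reactants: 8 cis ketone
Product: 10 tert-butyl(dimethyl){[(1S,6S)-3-methyl-6-(prop-1-en-2-yl)cyclohex-2-en-1-yl]methoxy}silane, via trans ketone 9 (not isolated)
Conditions: KOt-Bu (0.3 equiv), t-BuOH/THF, rt, 3 h; then Ph3P=CH2 (from Ph3PCH3Br + KOt-Bu), THF, 0 °C → rt
Reagents that add atoms: methyltriphenylphosphonium bromide, C[P+](c1ccccc1)(c1ccccc1)c1ccccc1.[Br-]
Why: Base-mediated epimerisation α to the ketone gives the thermodynamically preferred trans-diequatorial ketone 9, which is methylenated in the same flask by a Wittig reaction, so the isopropenyl-bearing carbon is set (S) under thermodynamic control and is fixed once the carbonyl is gone.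

**Step 6**
Reactants: 10 silyl ether
Product: 11 [(1S,6S)-3-methyl-6-(prop-1-en-2-yl)cyclohex-2-en-1-yl]methanol
Conditions: Bu4NF, THF, 0 °C → rt
Reagents that add atoms: none
Why: Fluoride-mediated desilylation frees the homoallylic alcohol needed as directing group and leaves both alkenes untouched.

**Step 7**
Reactants: 11 homoallylic alcohol
Product: 12 [(1S,4S,5S,6R)-1-methyl-4-(prop-1-en-2-yl)-7-oxabicyclo[4.1.0]heptan-5-yl]methanol
Conditions: VO(acac)2 (3 mol%), t-BuOOH (1.3 equiv), CH2Cl2, 0 °C → rt
Reagents that add atoms: tert-butyl hydroperoxide, CC(C)(C)OO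
Why: Vanadium-catalysed hydroxyl-directed epoxidation, in which the homoallylic alkoxide binds the vanadium alkylperoxide and delivers oxygen to the trisubstituted ring alkene on the face of the CH2OH group, which sets both oxirane carbons cis to that substituent and trans to isopropenyl and leaves the more distant, less electron-rich isopropenyl alkene alone.

**Step 8**
Reactants: 12 epoxy alcohol
Product: 13 [(1S,4S,5S,6R)-1-methyl-4-(prop-1-en-2-yl)-7-oxabicyclo[4.1.0]heptan-5-yl]methyl methanesulfonate
Conditions: MsCl, Et3N, CH2Cl2, −20 → 0 °C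
Reagents that add atoms: methanesulfonyl chloride, CS(=O)(=O)Cl
Why: Mesylation of the primary alcohol under mild base gives the sulfonate electrophile for the coupling without opening the oxirane or touching a stereocentre.

**Step 9**
Reactants: 14 isoprene (2-methylbuta-1,3-diene); 7 but-3-en-2-one
Product: 15 1-[(1R)-4-methylcyclohex-3-en-1-yl]ethan-1-one
Conditions: catalyst of step 4 (15 mol%), CH2Cl2, −78 → −20 °C
Reagents that add atoms: none
Why: Enantioselective Diels–Alder reaction with the same oxazaborolidinium catalyst, in which the 2-methyl group of isoprene directs the acetyl group para and the same shielded enone face as in step 4 gives the (R) stereocentre that becomes the side-chain-bearing carbon of ring B.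

**Step 10**
Reactants: 15 (R)-ketone
Product: 17 1-[(1R)-4-methylcyclohex-3-en-1-yl]ethenyl trifluoromethanesulfonate, via potassium enolate 16 (not isolated)
Conditions: KN(SiMe3)2, THF, −78 °C (ketone added to base); then PhNTf2, −78 → 0 °C
Reagents that add atoms: N-phenylbis(trifluoromethanesulfonimide), O=S(=O)(N(c1ccccc1)S(=O)(=O)C(F)(F)F)C(F)(F)F (KN(SiMe3)2 supplies only the potassium of 16)
Why: Kinetic deprotonation of the methyl group at −78 °C with inverse addition and O-sulfonylation of enolate 16 (enol triflate formation) give the terminal alkenyl triflate while the α-stereocentre is neither deprotonated nor racemised.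

**Step 11**
Reactants: 17 dienyl triflate
Product: 19 1-[(1R,3S,4S)-3,4-dihydroxy-4-methylcyclohexyl]ethenyl trifluoromethanesulfonate, via epoxide mixture 18 (not isolated)
Conditions: mCPBA, CH2Cl2, 0 °C; then 5% aq. H2SO4, THF, 0 °C → rt
Reagents that add atoms: 3-chloroperoxybenzoic acid, OOC(=O)c1cccc(Cl)c1; water, O
Why: Prilezhaev epoxidation of the electron-rich trisubstituted alkene (the enol triflate alkene is deactivated) followed by acid-catalysed trans-diaxial (Fürst–Plattner) hydrolysis, in which both epoxide diastereomers converge mainly on the diaxial diol with the tertiary hydroxyl cis and the secondary hydroxyl trans to the side chain, sets the tertiary carbinol centre.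

**Step 12**
Reactants: 19 diol
Product: 21 1-[(1R,3S,4S)-3-hydroxy-4-methyl-4-(trimethylsilyloxy)cyclohexyl]ethenyl trifluoromethanesulfonate, via bis-silyl ether 20 (not isolated)
Conditions: Me3SiCl (3 equiv), imidazole, DMF, rt; then MeOH, PPTS (cat.), 0 °C
Reagents that add atoms: chlorotrimethylsilane, C[Si](C)(C)Cl
Why: Exhaustive silylation followed by selective acid-catalysed methanolysis of the secondary trimethylsilyl ether (tertiary trimethylsilyl ethers cleave far more slowly) masks only the tertiary hydroxyl, which would otherwise close to an epoxide in step 13.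

**Step 13**
Reactants: 21 mono-silyl ether
Product: 23 1-[(1R,3R,4S)-3-bromo-4-methyl-4-(trimethylsilyloxy)cyclohexyl]ethenyl trifluoromethanesulfonate, via secondary triflate 22 (not isolated)
Conditions: Tf2O, 2,6-lutidine, CH2Cl2, −40 °C; then Bu4NBr (3 equiv), −40 °C → rt
Reagents that add atoms: tetrabutylammonium bromide, CCCC[N+](CCCC)(CCCC)CCCC.[Br-]; trifluoromethanesulfonic anhydride, O=S(=O)(OS(=O)(=O)C(F)(F)F)C(F)(F)F (its atoms stay only in 22)
Why: Triflation and SN2 displacement, in which bromide attacks the axial secondary triflate 22 from the equatorial side with inversion, places bromine equatorial and cis to the silyloxy group (the poorly nucleophilic silyl ether oxygen cannot compete by epoxide formation) and so sets the C–Br stereocentre.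

**Step 14**
Reactants: 13 ring A epoxy mesylate (1.3 equiv); 23 ring B enol triflate
Product: 25 (1S,2R,4R)-2-bromo-1-methyl-4-{3-[(1S,4S,5R,6R)-1-methyl-4-(prop-1-en-2-yl)-7-oxabicyclo[4.1.0]heptan-5-yl]prop-1-en-2-yl}cyclohexan-1-ol (CNP0213097.1), via silyl ether 24 (not isolated)
Conditions: NiBr2(dme) (10 mol%), 4,4′-di-tert-butyl-2,2′-bipyridine (12 mol%), Co(Pc) (C32H16CoN8, 5 mol%), Mn powder (3 equiv), DMA, 40 °C; then Bu4NF, AcOH, THF, 0 °C
Reagents that add atoms: none
Why: Proposed new method: cobalt-gated nickel cross-electrophile coupling of an enol triflate with an unactivated primary alkyl mesylate, in which bipyridine-ligated zerovalent nickel adds oxidatively to the C–OTf bond of 23, monovalent cobalt phthalocyanine (formed from Co(Pc) and Mn) displaces the mesylate of 13 by SN2 and the resulting alkylcobalt hands the primary alkyl group as a short-lived radical to the alkenylnickel, which reductively eliminates the C(sp2)–C(sp3) bond, the SN2 gate and the absence of halide additives being intended to leave the hindered secondary bromide, the oxirane and the alkenes as spectators; the closest known reaction type is nickel/cobalt dual-catalysed reductive cross-electrophile coupling of aryl halides with benzyl or alkyl sulfonates, which to my knowledge has not been shown for an α-branched enol triflate with a β-branched epoxy mesylate beside an alkyl bromide, and buffered fluoride then cleaves the silyl ether without touching any stereocentre.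

## Compound list

1 | 2-methylbut-1-en-3-yne | C=C(C)C#C | starting material
2 | formaldehyde (used as paraformaldehyde) | C=O | starting material
3 | (3-methylbut-3-en-1-yn-1-yl)lithium | [Li]C#CC(C)=C | intermediate
4 | 4-methylpent-4-en-2-yn-1-ol | C=C(C)C#CCO | intermediate
5 | (2E)-4-methylpenta-2,4-dien-1-ol | C=C(C)/C=C/CO | intermediate
6 | tert-butyl(dimethyl){[(2E)-4-methylpenta-2,4-dien-1-yl]oxy}silane | C=C(C)/C=C/CO[Si](C)(C)C(C)(C)C | intermediate
7 | but-3-en-2-one (methyl vinyl ketone) | C=CC(C)=O | starting material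
8 | 1-[(1R,2S)-2-({[tert-butyl(dimethyl)silyl]oxy}methyl)-4-methylcyclohex-3-en-1-yl]ethan-1-one | CC(C)(C)[Si](C)(C)OC[C@@H]1[C@H](C(C)=O)CCC(C)=C1 | intermediate
9 | 1-[(1S,2S)-2-({[tert-butyl(dimethyl)silyl]oxy}methyl)-4-methylcyclohex-3-en-1-yl]ethan-1-one | CC(C)(C)[Si](C)(C)OC[C@@H]1[C@@H](C(C)=O)CCC(C)=C1 | intermediate
10 | tert-butyl(dimethyl){[(1S,6S)-3-methyl-6-(prop-1-en-2-yl)cyclohex-2-en-1-yl]methoxy}silane | CC(C)(C)[Si](C)(C)OC[C@@H]1[C@@H](C(C)=C)CCC(C)=C1 | intermediate
11 | [(1S,6S)-3-methyl-6-(prop-1-en-2-yl)cyclohex-2-en-1-yl]methanol | OC[C@@H]1[C@@H](C(C)=C)CCC(C)=C1 | intermediate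
12 | [(1S,4S,5S,6R)-1-methyl-4-(prop-1-en-2-yl)-7-oxabicyclo[4.1.0]heptan-5-yl]methanol | OC[C@@H]1[C@@H](C(C)=C)CC[C@]2(C)O[C@H]12 | intermediate
13 | [(1S,4S,5S,6R)-1-methyl-4-(prop-1-en-2-yl)-7-oxabicyclo[4.1.0]heptan-5-yl]methyl methanesulfonate | CS(=O)(=O)OC[C@@H]1[C@@H](C(C)=C)CC[C@]2(C)O[C@H]12 | intermediate
14 | isoprene (2-methylbuta-1,3-diene) | C=CC(C)=C | starting material
15 | 1-[(1R)-4-methylcyclohex-3-en-1-yl]ethan-1-one | CC(=O)[C@@H]1CCC(C)=CC1 | intermediate
16 | potassium 1-[(1R)-4-methylcyclohex-3-en-1-yl]ethen-1-olate | C=C([O-])[C@@H]1CCC(C)=CC1.[K+] | intermediate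
17 | 1-[(1R)-4-methylcyclohex-3-en-1-yl]ethenyl trifluoromethanesulfonate | C=C(OS(=O)(=O)C(F)(F)F)[C@@H]1CCC(C)=CC1 | intermediate
18 | 1-[(4R)-1-methyl-7-oxabicyclo[4.1.0]heptan-4-yl]ethenyl trifluoromethanesulfonate (both epoxide diastereomers) | C=C(OS(=O)(=O)C(F)(F)F)[C@@H]1CCC2(C)OC2C1 | intermediate
19 | 1-[(1R,3S,4S)-3,4-dihydroxy-4-methylcyclohexyl]ethenyl trifluoromethanesulfonate | C=C(OS(=O)(=O)C(F)(F)F)[C@@H]1CC[C@](C)(O)[C@@H](O)C1 | intermediate
20 | 1-[(1R,3S,4S)-4-methyl-3,4-bis(trimethylsilyloxy)cyclohexyl]ethenyl trifluoromethanesulfonate | C=C(OS(=O)(=O)C(F)(F)F)[C@@H]1CC[C@](C)(O[Si](C)(C)C)[C@@H](O[Si](C)(C)C)C1 | intermediate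
21 | 1-[(1R,3S,4S)-3-hydroxy-4-methyl-4-(trimethylsilyloxy)cyclohexyl]ethenyl trifluoromethanesulfonate | C=C(OS(=O)(=O)C(F)(F)F)[C@@H]1CC[C@](C)(O[Si](C)(C)C)[C@@H](O)C1 | intermediate
22 | 1-[(1R,3S,4S)-4-methyl-3-(trifluoromethanesulfonyloxy)-4-(trimethylsilyloxy)cyclohexyl]ethenyl trifluoromethanesulfonate | C=C(OS(=O)(=O)C(F)(F)F)[C@@H]1CC[C@](C)(O[Si](C)(C)C)[C@@H](OS(=O)(=O)C(F)(F)F)C1 | intermediate
23 | 1-[(1R,3R,4S)-3-bromo-4-methyl-4-(trimethylsilyloxy)cyclohexyl]ethenyl trifluoromethanesulfonate | C=C(OS(=O)(=O)C(F)(F)F)[C@@H]1CC[C@](C)(O[Si](C)(C)C)[C@H](Br)C1 | intermediate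
24 | trimethylsilyl ether of 25 at the tertiary hydroxyl | C=C(C[C@@H]1[C@@H](C(=C)C)CC[C@]2(C)O[C@H]12)[C@@H]1CC[C@](C)(O[Si](C)(C)C)[C@H](Br)C1 | intermediate
25 | (1S,2R,4R)-2-bromo-1-methyl-4-{3-[(1S,4S,5R,6R)-1-methyl-4-(prop-1-en-2-yl)-7-oxabicyclo[4.1.0]heptan-5-yl]prop-1-en-2-yl}cyclohexan-1-ol | C=C(C[C@@H]1[C@@H](C(=C)C)CC[C@]2(C)O[C@H]12)[C@@H]1CC[C@](C)(O)[C@H](Br)C1 | target

## Step count and risks

Total step count: 14. Longest linear sequence: 9 steps (steps 1–8, then 14); the ring B branch is steps 9–13.

The three steps most likely to fail: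

Step 14 (the proposed new coupling). The cobalt nucleophile may be slow at the β-branched mesylate, low-valent nickel may attack the secondary bromide, and the primary radical may abstract an allylic hydrogen of the isopropenyl methyl group. Minor diastereomers from the small amount of wrong enantiomer in each fragment are removed by chromatography here. The fallback uses known chemistry, sets out from 13 and comes back at 24. Finkelstein exchange of mesylate 13 (NaI, NaHCO3, acetone, 45 °C) gives the epoxy iodide (1S,4S,5R,6R)-5-(iodomethyl)-1-methyl-4-(prop-1-en-2-yl)-7-oxabicyclo[4.1.0]heptane F1. Zinc insertion (Zn dust, LiCl, THF, 35 °C) gives the alkylzinc iodide {[(1S,4S,5R,6R)-1-methyl-4-(prop-1-en-2-yl)-7-oxabicyclo[4.1.0]heptan-5-yl]methyl}zinc iodide F2. Negishi coupling of this reagent with enol triflate 23 (Pd(dppf)Cl2 5 mol%, THF/NMP, 40 °C) gives silyl ether 24, which is desilylated as in step 14. In this polar cycle zerovalent palladium does not engage the secondary bromide and no free radical is formed.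

Step 13. E2 elimination of the axial triflate and slow substitution next to the fully substituted carbon can erode the yield. The fallback replaces steps 11–13 by a halogen relay, sets out from 17 and comes back at 23. N-Iodosuccinimide in acetone/water adds iodine anti to the side chain, and water opens the iodonium ion diaxially at the tertiary carbon to give the iodohydrin 1-[(1R,3S,4S)-4-hydroxy-3-iodo-4-methylcyclohexyl]ethenyl trifluoromethanesulfonate F3. N-(Trimethylsilyl)imidazole gives its tertiary trimethylsilyl ether 1-[(1R,3S,4S)-3-iodo-4-methyl-4-(trimethylsilyloxy)cyclohexyl]ethenyl trifluoromethanesulfonate F4. Bu4NBr in DMF at 40 °C then displaces the axial iodide with inversion to give 23.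

Step 4. Enantio- and endo-selectivity with methyl vinyl ketone and the acid-sensitive dienyl silyl ether are not assured. The fallback switches to iminium organocatalysis, sets out from 6 and comes back at 8. Diels–Alder reaction of 6 with acrolein (5-benzyl-2,2,3-trimethylimidazolidin-4-one hydrochloride, enantiomer chosen for the required face, MeCN/H2O, −10 °C) gives the endo aldehyde (1R,2S)-2-({[tert-butyl(dimethyl)silyl]oxy}methyl)-4-methylcyclohex-3-ene-1-carbaldehyde F5. MeMgBr (THF, −78 °C) gives the carbinol 1-[(1R,2S)-2-({[tert-butyl(dimethyl)silyl]oxy}methyl)-4-methylcyclohex-3-en-1-yl]ethan-1-ol F6 as an epimer mixture at the new carbinol carbon. Dess–Martin periodinane oxidation then gives ketone 8.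

## Further compounds

F1 | step 14 | (1S,4S,5R,6R)-5-(iodomethyl)-1-methyl-4-(prop-1-en-2-yl)-7-oxabicyclo[4.1.0]heptane | IC[C@@H]1[C@@H](C(C)=C)CC[C@]2(C)O[C@H]12
F2 | step 14 | {[(1S,4S,5R,6R)-1-methyl-4-(prop-1-en-2-yl)-7-oxabicyclo[4.1.0]heptan-5-yl]methyl}zinc iodide | I[Zn]C[C@@H]1[C@@H](C(C)=C)CC[C@]2(C)O[C@H]12
F3 | step 13 | 1-[(1R,3S,4S)-4-hydroxy-3-iodo-4-methylcyclohexyl]ethenyl trifluoromethanesulfonate | C=C(OS(=O)(=O)C(F)(F)F)[C@@H]1CC[C@](C)(O)[C@@H](I)C1
F4 | step 13 | 1-[(1R,3S,4S)-3-iodo-4-methyl-4-(trimethylsilyloxy)cyclohexyl]ethenyl trifluoromethanesulfonate | C=C(OS(=O)(=O)C(F)(F)F)[C@@H]1CC[C@](C)(O[Si](C)(C)C)[C@@H](I)C1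
F5 | step 4 | (1R,2S)-2-({[tert-butyl(dimethyl)silyl]oxy}methyl)-4-methylcyclohex-3-ene-1-carbaldehyde | CC(C)(C)[Si](C)(C)OC[C@@H]1[C@H](C=O)CCC(C)=C1
F6 | step 4 | 1-[(1R,2S)-2-({[tert-butyl(dimethyl)silyl]oxy}methyl)-4-methylcyclohex-3-en-1-yl]ethan-1-ol (both carbinol epimers) | CC(C)(C)[Si](C)(C)OC[C@@H]1[C@H](C(C)O)CCC(C)=C1
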